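The same charge goes into a closed flask, a dosed flask and two flow tanks, and you want to know which of them holds more open intermediate than the others when it is read.

| flask | substrate | partner | protic impurity | remark | time |
|---|---|---|---|---|---|
| north-east | 0.20 M | 1 equiv | 0.10 M | run made earlier |  |
| north-west | 0.20 M | 1 equiv | 0.14 M | run made earlier |  |
| west | 0.20 M | 1 equiv | 0.22 M | run made earlier |  |
| epsilon | 0.20 M | 1.00 equiv | 0.100 M | everything together in a closed stirred flask, run for 5.0 min | 5.0 min |
| beta | 0.20 M (fed, over 4.00 min) | 1.00 equiv | 0.100 M | all but substrate at the start; substrate goes in evenly over 4.00 min, the run ends at 5.0 min | 5.0 min |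
| alpha | 0.20 M | 1.00 equiv | 0.100 M | one stirred flow tank at steady state, fed with the mixture as stated, mean residence time 5.0 min |  |
| theta | 0.20 M | 1.00 equiv | 0.100 M | one stirred flow tank at steady state, fed with the mixture as stated, mean residence time 15.0 min |  |

| run | time / min | open intermediate / % | target / % | substrate / % |
|---|---|---|---|---|
| north-east | 0.250 | 13.0 | 0.5 | 85.7 |
| north-east | 0.417 | 22.1 | 1.0 | 78.0 |
| north-east | 0.667 | 32.1 | 1.3 | 66.5 |
| north-east | 1.00 | 42.8 | 3.2 | 54.3 |
| north-east | 2.00 | 57.9 | 11.8 | 30.5 |
| north-east | 3.00 | 62.7 | 20.6 | 16.7 |
| north-west | 0.833 | 38.1 | 2.2 | 61.4 |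
| north-west | 1.50 | 52.8 | 6.4 | 40.4 |
| north-west | 2.50 | 64.2 | 13.0 | 22.9 |
| north-west | 3.00 | 67.4 | 16.4 | 15.7 |
| north-west | 4.00 | 70.1 | 20.9 | 9.2 |
| north-west | 5.00 | 71.7 | 23.2 | 5.5 |
| west | 0.833 | 38.2 | 1.0 | 60.7 |
| west | 1.50 | 54.8 | 4.4 | 41.0 |
| west | 2.50 | 68.2 | 8.4 | 22.3 |
| west | 3.00 | 73.6 | 11.3 | 16.5 |
| west | 4.00 | 79.6 | 12.2 | 9.6 |
| west | 5.00 | 81.8 | 13.2 | 4.5 |

(readings scatter by 0.5 percentage points)

* the set-up with the highest amount of open intermediate at the outlet or at the end, in percent of the substrate put in ("none" if the first two lie within 2 percentage points) (epsilon / beta / alpha / theta / none)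
* amount of open intermediate at the outlet or at the end, in percent of the substrate put in, epsilon
* amount of open intermediate at the outlet or at the end, in percent of the substrate put in, beta
* amount of open intermediate at the outlet or at the end, in percent of the substrate put in, alpha
* amount of open intermediate at the outlet or at the end, in percent of the substrate put in, theta

- the stated concentrations are those of everything mixed, before any reaction; amounts are the same in each set-up
- the feed brings no volume worth counting
- the earlier runs were made in a closed, stirred flask

One thing in the earlier runs looks wrong at first. At 3.00 min the north-east run has 16.7% of its substrate left and the west run 16.5%, equal within the scatter of 0.5 percentage points, yet the west run holds about half the target, 11.3% against 20.6%. The west run was charged with 0.22 M of protic impurity, the north-east run with 0.10 M.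

It clears up when you reckon the fraction left and not the fraction made. The logarithm of the fraction left, divided by the time, gives 0.597 /min, 0.617 /min and 0.601 /min in the three runs. Their mean, 0.605 /min, is a reading of the substrate's first-order rate constant. So within the scatter the three runs lose substrate at one pace, and they differ in what comes after open intermediate is made.

My own reckoning carries this constant to each vessel. Epsilon keeps 4.86% of its substrate. Beta, averaged over its feed, keeps 20.6%. A tank keeps one over one plus the constant times the residence time: 24.9% in alpha and 9.93% in theta. The readings of substrate, open intermediate and target in the north-east run at 3.00 min add up to 100%, so open intermediate is what substrate and target leave over. By this reckoning epsilon has less substrate left than beta, a head start of 16 points, so beta can pass epsilon only if epsilon's target exceeds beta's by more than that.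

The forecast says beta, with 62% for epsilon, 64% for beta, 51.5% for alpha and 55.5% for theta: “Beta's lead over epsilon is marginal.”

The flask gives epsilon: 63.7% in epsilon, 58.3% in beta, 49.9% in alpha and 49.6% in theta.

    target → over-reaction product (k = 1.80 × 10⁻⁵ /s)
    open intermediate + second intermediate → target (k = 0.0920 /M/s)
    2 second intermediate → homo product (k = 0.0480 /M/s)
    substrate → open intermediate (k = 0.0100 /s)
    partner → second intermediate (k = 0.00600 /s)
    partner + protic impurity → quenched reagent (k = 0.290 /M/s)

Target stands at 31.2% in epsilon and 20.9% in beta, a difference of 10 points, less than the head start of 16 points, so epsilon stays ahead by 5.4 points.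

Carried to the neighbour of epsilon with 1.70 equiv of partner, the constant again gives 4.86% of substrate left. That flask holds 4.98%, with 53.9% target and 41.0% open intermediate.

The numbers in the tables were generated by integration for substances that don't exist; scatter was added.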